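Retrosynthetic cuts, in order: the C11–O aryl ether; C1–H and C2–H of the acetoxy ketone; the second C4–CH3 bond together with C5–H; C9–C10 (ring B); C8–C9; C5–C6.
Enabling feature: in ring A (C1–C5, C10) the C3 ketone has oxygen on the adjacent C2 and lies para to the quaternary C10. Ring A is therefore a 2-alkoxyphenol alkylated at its para carbon, and C9–C8(=C12) of ring B is the allyl unit that alkylates it.
Forward order: ring A is bought as an arene. C6–C7–C8≡C12 is joined by Negishi coupling and C9–C11 by reductive alkyne–aldehyde coupling. Ring B then closes by dearomatization, ring A is reduced and methylated, and the coumarin is attached last.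
Control element: the tether sits on the central allyl carbon C8, so both C9 and C12 could close a six-membered ring. A Me3Si group on C12 steers attack to C9 and is later exchanged for iodine and then hydrogen.
Stereochemistry: C9 comes from a CBS reduction and is relayed by double inversion at palladium. C10 comes from the chair-like closure (C11 anti to the C10 methyl). C5 comes from axial protonation in the dissolving-metal step. C2 comes from kinetic protonation of a copper enolate opposite the axial C4 and C10 methyls.

Key step: step 11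

Remark: atoms carry drimane numbers (C11 on C9, C12 on C8); "methyl face" is the face bearing the C10 methyl; TBS = tert-butyldimethylsilyl, TBSO = its oxy group, Bn = benzyl; descriptor changes at C9 and C10 along the route reflect CIP priorities only; the intermediates between the first conjugate reduction and the diosphenol are carried as C2 epimer mixtures because C2 becomes trigonal again.

Step 1
Reactants: 1 4-bromo-3,5-dimethylphenol
Product: 2 3-bromo-6-hydroxy-2,4-dimethylbenzaldehyde
Conditions: MgCl2, Et3N, (CH2O)n, MeCN, reflux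
Reagents that add atoms: formaldehyde (as paraformaldehyde), C=O
Why: Casnati–Skattebøl ortho-formylation of the magnesium phenoxide; the two free ortho positions are equivalent, so the carbon that becomes C3 is functionalised without a regiochemical choice.

Step 2
Reactants: 2 3-bromo-6-hydroxy-2,4-dimethylbenzaldehyde
Product: 3 6-(benzyloxy)-3-bromo-2,4-dimethylbenzaldehyde
Conditions: BnBr, K2CO3, DMF, 50 °C
Reagents that add atoms: benzyl bromide, BrCc1ccccc1
Why: Williamson etherification of the future C2 oxygen; benzyl survives every step up to the dissolving-metal reduction, which then removes it at no extra cost.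

Step 3
Reactants: 3 6-(benzyloxy)-3-bromo-2,4-dimethylbenzaldehyde
Product: 5 6-(benzyloxy)-3-bromo-2,4-dimethylphenol, via aryl formate 4 (not isolated)
Conditions: mCPBA, CH2Cl2, rt; then K2CO3 (cat.), MeOH, rt
Reagents that add atoms: 3-chloroperbenzoic acid, O=C(OO)c1cccc(Cl)c1
Why: Baeyer–Villiger (Dakin-type) oxidation in which the electron-rich aryl group migrates, followed by methanolysis of the formate, so the two catechol oxygens (C2–OBn, C3–OH) are differentiated by construction.

Step 4
Reactants: 5 6-(benzyloxy)-3-bromo-2,4-dimethylphenol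
Product: 6 [6-(benzyloxy)-3-bromo-2,4-dimethylphenoxy](tert-butyl)dimethylsilane
Conditions: TBSCl, imidazole, DMF, 40 °C
Reagents that add atoms: tert-butyldimethylsilyl chloride, CC(C)(C)[Si](C)(C)Cl
Why: Standard silylation masks the acidic, oxidation-prone phenol during the organometallic and oxidation steps and can later be removed selectively as an aryl silyl ether.

Step 5
Reactants: 6 [6-(benzyloxy)-3-bromo-2,4-dimethylphenoxy](tert-butyl)dimethylsilane; 7 (4-bromobut-1-yn-1-yl)trimethylsilane
Product: 9 {4-[4-(benzyloxy)-3-(TBSO)-2,6-dimethylphenyl]but-1-yn-1-yl}trimethylsilane, via alkylzinc bromide 8 (not isolated)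
Conditions: 7, Zn dust, I2 (5 mol%), DMA, 80 °C; then 6, Pd(OAc)2 (2 mol%), SPhos (4 mol%), THF, 60 °C
Reagents that add atoms: none
Why: Negishi sp2–sp3 coupling forms C5–C6; the bulky biaryl phosphine lets the di-ortho-methylated bromide couple faster than the primary alkyl group undergoes β-hydride elimination.

Step 6
Reactants: 9 {4-[4-(benzyloxy)-3-(TBSO)-2,6-dimethylphenyl]but-1-yn-1-yl}trimethylsilane; 10 (TBSO)acetaldehyde
Product: 11 (3E)-5-[4-(benzyloxy)-3-(TBSO)-2,6-dimethylphenyl]-1-(TBSO)-3-[(trimethylsilyl)methylidene]pentan-2-ol (racemic at C9)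
Conditions: Ni(cod)2 (10 mol%), PBu3 (20 mol%), Et3B (2 equiv), toluene, rt
Reagents that add atoms: none
Why: Nickel-catalysed reductive alkyne–aldehyde coupling forms C8–C9 at the alkyne carbon remote from silicon, and H and C9 add syn, which gives the E-vinylsilane with silicon cis to C7.

Step 7
Reactants: 11 racemic allylic alcohol
Product: 12 (3E)-5-[4-(benzyloxy)-3-(TBSO)-2,6-dimethylphenyl]-1-(TBSO)-3-[(trimethylsilyl)methylidene]pentan-2-one
Conditions: Dess–Martin periodinane, CH2Cl2, 0 °C to rt
Reagents that add atoms: none
Why: Dess–Martin oxidation of the allylic alcohol erases the racemic centre under neutral conditions that leave the silyl ethers, the benzyl ether and the vinylsilane untouched.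

Step 8
Reactants: 12 β-silyl enone
Product: 13 (2R,3E)-5-[4-(benzyloxy)-3-(TBSO)-2,6-dimethylphenyl]-1-(TBSO)-3-[(trimethylsilyl)methylidene]pentan-2-ol (9R)
Conditions: (R)-2-methyl-CBS-oxazaborolidine (20 mol%), BH3·SMe2, THF, −30 °C; MeOH quench
Reagents that add atoms: none
Why: Corey–Bakshi–Shibata reduction in which the α-branched alkenyl group acts as the large and CH2OTBS as the small substituent, so the R catalyst should deliver hydride to give the 9R carbinol.

Step 9
Reactants: 13 (9R)-allylic alcohol
Product: 14 methyl (9R)-carbonate of 13 (aryl TBS ether retained)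
Conditions: ClCO2Me, pyridine, DMAP (cat.), CH2Cl2, 0 °C
Reagents that add atoms: methyl chloroformate, COC(=O)Cl
Why: Acylation of the secondary allylic alcohol, without touching C9, installs the leaving group that releases its own base on ionization.

Step 10
Reactants: 14 methyl (9R)-carbonate
Product: 15 methyl (2R,3E)-5-[4-(benzyloxy)-3-hydroxy-2,6-dimethylphenyl]-1-(TBSO)-3-[(trimethylsilyl)methylidene]pentan-2-yl carbonate
Conditions: KHF2, MeOH, rt
Reagents that add atoms: none
Why: Fluoride cleaves the aryl silyl ether (phenoxide leaving group) far faster than the primary alkyl TBS ether, and the weakly acidic medium leaves the carbonate and the vinylsilane alone.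

Step 11
Reactants: 15 phenol allylic carbonate
Product: 16 (9R,10R,8(12)E)-2-(benzyloxy)-11-(TBSO)-12-(trimethylsilyl)-13-nordrima-1,4,8(12)-trien-3-one (C11 and the C10 methyl on opposite faces)
Conditions: Pd2(dba)3·CHCl3 (5 mol%), 1,2-bis(diphenylphosphino)ethane (12 mol%), degassed THF, 40 °C, no added base
Reagents that add atoms: none
Why: Proposed new method: Zerovalent palladium ionizes the C9 carbonate with inversion, the methyl carbonate anion loses CO2, methoxide deprotonates the phenol, and the phenoxide attacks the allyl terminus C9 through its methyl-bearing para carbon C10 on the face away from the metal; the closest known reactions are the palladium- and iridium-catalysed intramolecular allylic dearomatizations of para-substituted phenols (spirodienones from terminally tethered allyl units) and the silicon-directed Tsuji–Trost alkylation that gives vinylsilanes. Ring B closes as a six-membered ring onto the terminus of a centrally tethered allyl unit, so that C8 and C9 both become ring atoms (endo with respect to C8–C9) and C8=C12 is left exocyclic. C9 is fixed by the double inversion, that is, net retention of the 9R centre of 15. C10 is fixed by a chair-like transition state with C11 in the syn position of the allyl unit (cis to C7, the arrangement that avoids allylic 1,3-strain with C12–H), which puts C11 axial on ring B and anti to the axial C10 methyl. The step needs attack at C9 and not at C12, which would close a six-membered ring equally well, and the Me3Si group secures this because it shields C12 and soft nucleophiles attack silyl-substituted allylpalladium units at the carbon remote from silicon. It also needs para attack at C10 rather than ortho attack at C4 (also six-membered) or O-alkylation (eight-membered): C10 carries the largest carbon coefficient of the phenoxide HOMO and is flanked by C1–H instead of the oxido carbon, no coordinating metal cation is present under the base-free conditions, and in the ortho mode the CH2OTBS group would have to lie over the C3 oxygen.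

Step 12
Reactants: 16 cross-conjugated dienone
Product: 17 (9R,10S,8(12)E)-2-(benzyloxy)-11-(TBSO)-12-(trimethylsilyl)-13-nordrima-4,8(12)-dien-3-one (C2 epimers)
Conditions: Cu(OAc)2·H2O (5 mol%), 1,2-bis(diphenylphosphino)benzene (5 mol%), (EtO)2MeSiH, t-BuOH, toluene, 0 °C to rt
Reagents that add atoms: none
Why: Copper hydride conjugate reduction reaches only C1, the sole hydrogen-bearing β-carbon (the tetrasubstituted C4=C5 enone and the vinylsilane are inert), and removing the dienone at once avoids dienone–phenol rearrangement and aromatizing loss of the allylic C9 under the electron-transfer conditions of step 14.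

Step 13
Reactants: 17 vinylsilane enone
Product: 18 (9R,10S,8(12)E)-2-(benzyloxy)-12-iodo-11-(TBSO)-13-nordrima-4,8(12)-dien-3-one (C2 epimers)
Conditions: NIS, 2,6-lutidine, (CF3)2CHOH, 0 °C
Reagents that add atoms: N-iodosuccinimide, O=C1CCC(=O)N1I
Why: Electrophilic ipso-iododesilylation with retention of alkene geometry avoids the protic acid that protodesilylation would need (risk of exo-to-endo alkene migration) and installs a group that the next step removes anyway.

Step 14
Reactants: 18 vinyl iodide enone
Product: 20 (5S,9S,10R)-2-hydroxy-11-(TBSO)drim-8(12)-en-3-one (C2 epimers), via dilithium enolate alkoxide 19 (not isolated)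
Conditions: Li (excess), NH3(l)–THF, t-BuOH (3 equiv), −78 °C; isoprene; MeI, −78 to −33 °C; NH4Cl
Reagents that add atoms: iodomethane, CI
Why: Stork-type dissolving-metal reductive alkylation in which C5 is protonated axially opposite the C10 methyl (trans-decalin) and the regiodefined C3–C4 enolate is C-methylated to the gem-dimethyl group, while the same lithium cleaves the benzyl ether to the non-leaving C2 alkoxide and the vinyl iodide to the C12 methylene.

Step 15
Reactants: 20 α-ketol
Product: 22 (5S,9S,10R)-2-acetoxy-11-(TBSO)drima-1,8(12)-dien-3-one, via diosphenol 21 (not isolated)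
Conditions: Dess–Martin periodinane, CH2Cl2, 0 °C to rt; then Et3N, Ac2O, DMAP (cat.), 0 °C
Reagents that add atoms: acetic anhydride, CC(=O)OC(C)=O
Why: Oxidation of the α-ketol gives the 2,3-dione, which can enolize only towards C1 because C4 is quaternary, and O-acetylation of that diosphenol makes both C2 epimers converge on one enol acetate.

Step 16
Reactants: 22 2-acetoxy enone
Product: 23 (2R,5S,9S,10R)-2-acetoxy-11-(TBSO)drim-8(12)-en-3-one
Conditions: Cu(OAc)2·H2O (5 mol%), 1,2-bis(diphenylphosphino)benzene (5 mol%), (EtO)2MeSiH, t-BuOH, toluene, 0 °C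
Reagents that add atoms: none
Why: Copper hydride conjugate reduction delivers hydride to C1, and the copper enolate is protonated at C2 by bulky t-BuOH from the face opposite the two axial methyls on C4 and C10, which should place the acetate on the methyl face (2R) and spare the isolated C8=C12 alkene.

Step 17
Reactants: 23 TBS ether
Product: 24 (2R,5S,9S,10R)-2-acetoxy-11-hydroxydrim-8(12)-en-3-one
Conditions: HF·pyridine, pyridine, THF, 0 °C
Reagents that add atoms: none
Why: Buffered fluoride cleavage of the primary silyl ether is non-basic, so the epimerizable C2 centre, the acetate and the exocyclic alkene should stay in place.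

Step 18
Reactants: 24 primary alcohol; 25 isofraxidin (7-hydroxy-6,8-dimethoxycoumarin)
Product: 26 (2R,5S,9S,10R)-2-acetoxy-11-[(6,8-dimethoxy-2-oxo-2H-chromen-7-yl)oxy]drim-8(12)-en-3-one (CNP0183157.1)
Conditions: PPh3, DIAD, toluene–THF, 0 °C to rt
Reagents that add atoms: none
Why: Mitsunobu etherification in which the acidic 7-OH of the coumarin displaces the activated primary C11 oxygen under essentially neutral conditions, so no stereocentre is involved and C2 is not epimerized.

Compound list
1 | 4-bromo-3,5-dimethylphenol | Cc1cc(O)cc(C)c1Br | starting material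
2 | 3-bromo-6-hydroxy-2,4-dimethylbenzaldehyde | Cc1cc(O)c(C=O)c(C)c1Br | intermediate
3 | 6-(benzyloxy)-3-bromo-2,4-dimethylbenzaldehyde | Cc1cc(OCc2ccccc2)c(C=O)c(C)c1Br | intermediate
4 | 6-(benzyloxy)-3-bromo-2,4-dimethylphenyl formate (not isolated) | Cc1cc(OCc2ccccc2)c(OC=O)c(C)c1Br | intermediate
5 | 6-(benzyloxy)-3-bromo-2,4-dimethylphenol | Cc1cc(OCc2ccccc2)c(O)c(C)c1Br | intermediate
6 | [6-(benzyloxy)-3-bromo-2,4-dimethylphenoxy](tert-butyl)dimethylsilane | Cc1cc(OCc2ccccc2)c(O[Si](C)(C)C(C)(C)C)c(C)c1Br | intermediate
7 | (4-bromobut-1-yn-1-yl)trimethylsilane | C[Si](C)(C)C#CCCBr | starting material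
8 | [4-(trimethylsilyl)but-3-yn-1-yl]zinc bromide (not isolated) | C[Si](C)(C)C#CCC[Zn]Br | intermediate
9 | {4-[4-(benzyloxy)-3-(TBSO)-2,6-dimethylphenyl]but-1-yn-1-yl}trimethylsilane | Cc1cc(OCc2ccccc2)c(O[Si](C)(C)C(C)(C)C)c(C)c1CCC#C[Si](C)(C)C | intermediate
10 | (tert-butyldimethylsilyloxy)acetaldehyde | CC(C)(C)[Si](C)(C)OCC=O | starting material
11 | racemic E-allylic alcohol (Si cis to C7) | Cc1cc(OCc2ccccc2)c(O[Si](C)(C)C(C)(C)C)c(C)c1CC/C(=C\[Si](C)(C)C)C(O)CO[Si](C)(C)C(C)(C)C | intermediate
12 | E-β-silyl enone | Cc1cc(OCc2ccccc2)c(O[Si](C)(C)C(C)(C)C)c(C)c1CC/C(=C\[Si](C)(C)C)C(=O)CO[Si](C)(C)C(C)(C)C | intermediate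
13 | (9R)-E-allylic alcohol | Cc1cc(OCc2ccccc2)c(O[Si](C)(C)C(C)(C)C)c(C)c1CC/C(=C\[Si](C)(C)C)[C@@H](O)CO[Si](C)(C)C(C)(C)C | intermediate
14 | (9R)-methyl carbonate, aryl TBS ether | Cc1cc(OCc2ccccc2)c(O[Si](C)(C)C(C)(C)C)c(C)c1CC/C(=C\[Si](C)(C)C)[C@@H](OC(=O)OC)CO[Si](C)(C)C(C)(C)C | intermediate
15 | (9R)-methyl carbonate, free phenol (key-step precursor) | Cc1cc(OCc2ccccc2)c(O)c(C)c1CC/C(=C\[Si](C)(C)C)[C@@H](OC(=O)OC)CO[Si](C)(C)C(C)(C)C | intermediate
16 | (9R,10R)-fused 2-benzyloxy dienone with E-silylmethylidene at C8 (key-step product) | C[Si](C)(C)/C=C1\CCC2=C(C)C(=O)C(OCc3ccccc3)=C[C@@]2(C)[C@H]1CO[Si](C)(C)C(C)(C)C | intermediate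
17 | (9R,10S)-2-benzyloxy-4-en-3-one, vinylsilane, C2 epimers | C[Si](C)(C)/C=C1\CCC2=C(C)C(=O)C(OCc3ccccc3)C[C@@]2(C)[C@H]1CO[Si](C)(C)C(C)(C)C | intermediate
18 | (9R,10S)-2-benzyloxy-4-en-3-one, E-vinyl iodide, C2 epimers | I/C=C1\CCC2=C(C)C(=O)C(OCc3ccccc3)C[C@@]2(C)[C@H]1CO[Si](C)(C)C(C)(C)C | intermediate
19 | dilithium C3–C4 enolate C2 alkoxide (not isolated) | [Li+].[Li+].C=C1CC[C@@H]2C(C)=C([O-])C([O-])C[C@@]2(C)[C@H]1CO[Si](C)(C)C(C)(C)C | intermediate
20 | (5S,9S,10R)-2-hydroxy-11-(TBSO)drim-8(12)-en-3-one, C2 epimers | C=C1CC[C@@H]2C(C)(C)C(=O)C(O)C[C@@]2(C)[C@H]1CO[Si](C)(C)C(C)(C)C | intermediate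
21 | (5S,9S,10R)-2-hydroxy-11-(TBSO)drima-1,8(12)-dien-3-one, diosphenol (not isolated) | C=C1CC[C@@H]2C(C)(C)C(=O)C(O)=C[C@@]2(C)[C@H]1CO[Si](C)(C)C(C)(C)C | intermediate
22 | (5S,9S,10R)-2-acetoxy-11-(TBSO)drima-1,8(12)-dien-3-one | C=C1CC[C@@H]2C(C)(C)C(=O)C(OC(C)=O)=C[C@@]2(C)[C@H]1CO[Si](C)(C)C(C)(C)C | intermediate
23 | (2R,5S,9S,10R)-2-acetoxy-11-(TBSO)drim-8(12)-en-3-one | C=C1CC[C@@H]2C(C)(C)C(=O)[C@H](OC(C)=O)C[C@@]2(C)[C@H]1CO[Si](C)(C)C(C)(C)C | intermediate
24 | (2R,5S,9S,10R)-2-acetoxy-11-hydroxydrim-8(12)-en-3-one | C=C1CC[C@@H]2C(C)(C)C(=O)[C@H](OC(C)=O)C[C@@]2(C)[C@H]1CO | intermediate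
25 | isofraxidin | COc1cc2ccc(=O)oc2c(OC)c1O | starting material
26 | CNP0183157.1 | C=C1CC[C@@H]2C(C)(C)C(=O)[C@H](OC(C)=O)C[C@@]2(C)[C@H]1COc1c(OC)cc2ccc(=O)oc2c1OC | target

Total step count: 18. Longest linear sequence: 18 steps (1 to 26); 7, 10 and 25 enter as purchased fragments.

Steps most likely to fail

Step 11. Several processes could intervene:
- Ionization of the crowded, trisubstituted allyl carbonate may be slow.
- C-alkylation through the ortho carbon C4 may compete.
- The allyl complex may lose a β-hydrogen to give dienes.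
- Exchange of palladium between the allyl faces may erode the chirality transfer.

The fallback is a metal-free intramolecular para-alkylation of the phenolate (Winstein–Masamune type dearomatization) and sets out from 13. Hexachloroacetone and PPh3 replace the hydroxyl by chloride with inversion and without allylic shift, giving the (9S)-allylic chloride F1. KHF2 in MeOH then frees the phenol to give the chloro phenol F2. KOtBu in t-BuOH–THF closes ring B by SN2 displacement at C9 with a second inversion, with the silyl group again blocking the transposed mode at C12. The sequence comes back to the route at 16.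

Step 14. The enone radical anion may expel the C2 benzyloxy group. The C2 alkoxide may be O-methylated. The four reductive events may also fail to run to completion together.

The fallback takes the C2 oxygen out of the reduction and reinstalls it by autoxidation; it sets out from 18. SmI2 in THF–MeOH cleaves the α-alkoxy ketone to the 2-deoxy enone F3. Li/NH3 followed by MeI then performs the textbook reductive methylation (and deiodination) to give the 4,4-dimethyl ketone F4. O2 with KOtBu in t-BuOH oxidizes the only enolizable position, C2. The sequence comes back to the route at 21.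

Step 16. Facial selectivity of the C2 protonation may be poor. The acetyl group may migrate from O2 to O3 within the enolate. Alkoxide may epimerize C2 after the reduction.

The fallback sets C2 by hydride attack on a carbonyl instead of by protonation; it sets out from 21, isolated for this purpose. NaBH4 in MeOH–CH2Cl2 attacks both carbonyls from the face opposite the axial methyls, giving the (2R,3S)-cis-diol F5 with both hydroxyls on the methyl face. MeC(OMe)3 with catalytic camphorsulfonic acid gives the cyclic orthoacetate F6. Brief treatment with aqueous AcOH opens it under stereoelectronic control to the axial ester, the 2-acetate 3-alcohol F7. Dess–Martin oxidation of the C3 alcohol comes back to the route at 23.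

Further compounds
F1 | step 11 | (9S)-allylic chloride, aryl TBS ether | Cc1cc(OCc2ccccc2)c(O[Si](C)(C)C(C)(C)C)c(C)c1CC/C(=C\[Si](C)(C)C)[C@H](Cl)CO[Si](C)(C)C(C)(C)C
F2 | step 11 | (9S)-allylic chloride, free phenol | Cc1cc(OCc2ccccc2)c(O)c(C)c1CC/C(=C\[Si](C)(C)C)[C@H](Cl)CO[Si](C)(C)C(C)(C)C
F3 | step 14 | 2-deoxy 4-en-3-one, E-vinyl iodide | I/C=C1\CCC2=C(C)C(=O)CC[C@@]2(C)[C@H]1CO[Si](C)(C)C(C)(C)C
F4 | step 14 | (5S,9S,10R)-11-(TBSO)drim-8(12)-en-3-one | C=C1CC[C@@H]2C(C)(C)C(=O)CC[C@@]2(C)[C@H]1CO[Si](C)(C)C(C)(C)C
F5 | step 16 | (2R,3S,5S,9S,10R)-11-(TBSO)drim-8(12)-ene-2,3-diol | C=C1CC[C@@H]2C(C)(C)[C@H](O)[C@H](O)C[C@@]2(C)[C@H]1CO[Si](C)(C)C(C)(C)C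
F6 | step 16 | 2,3-O-(1-methoxyethylidene) orthoacetate of F5 | C=C1CC[C@@H]2C(C)(C)[C@@H]3OC(C)(OC)O[C@@H]3C[C@@]2(C)[C@H]1CO[Si](C)(C)C(C)(C)C
F7 | step 16 | (2R,3S,5S,9S,10R)-2-acetoxy-11-(TBSO)drim-8(12)-en-3-ol | C=C1CC[C@@H]2C(C)(C)[C@H](O)[C@H](OC(C)=O)C[C@@]2(C)[C@H]1CO[Si](C)(C)C(C)(C)C
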